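**Assumptions:** 5-Hydroxy-2(5H)-furanone is taken as purchasable (otherwise one step from furfural by O2/hν/rose bengal). Magnone B is drawn as its open hydroxy-ketone tautomer. Lignan labels used below: C7 is the ketone carbon, C9-OH is the hydroxyl on the future ring CH2 (target C5), and C9'-OH is the hydroxyl of the future CH2OH.

## Retrosynthetic overview
1. The aryl ketone comes from a bis(phenylthio)ketal, a masked acyl anion that is unmasked last.
2. The THF ring comes from O1–C2 closure: a benzylic cation is captured by the primary OH at the future C5 of an acyclic (2R,3R)-triol. This sets C2 trans.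
3. The triol comes from LiAlH4 reduction of a trans-3,4-disubstituted 5-menthyloxy-γ-lactone. The new ring uses the ArCH carbon in place of the lactone carbonyl carbon, so lactone-trans becomes THF 3,4-cis.
4. The lactone comes from a one-pot three-component conjugate addition/aldol. The partners are the lithiated veratraldehyde dithioacetal, (5R)-menthyloxybutenolide and 3,4,5-trimethoxybenzaldehyde.
5. Ring order: the sacrificial chiral butenolide is made first and opened in the reduction. The tetrahydrofuran is then the only target ring that is built.

## Route

**Step 1**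
Reactants: 1, 5-hydroxyfuran-2(5H)-one (racemic); 2, (−)-menthol (1R,2S,5R)
Product: 3, (5R)-5-[(1R,2S,5R)-menthyloxy]furan-2(5H)-one
Conditions: CSA (5 mol %), toluene, reflux, Dean–Stark; crystallise from hexane at −20 °C (mother liquor re-equilibrated with CSA)
Reagents that add atoms: (−)-menthol, CC(C)[C@@H]1CC[C@@H](C)C[C@H]1O
Why: In this acid-catalysed acetalisation the two acetal epimers interconvert under acid and only the (5R) epimer crystallises, which gives a diastereomerically pure relay stereocentre.

**Step 2**
Reactants: 4, 3,4-dimethoxybenzaldehyde; 5, thiophenol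
Product: 6, 4-[bis(phenylsulfanyl)methyl]-1,2-dimethoxybenzene
Conditions: PhSH (2.1 equiv), BF3·OEt2 (0.5 equiv), CH2Cl2, 0 °C → rt
Reagents that add atoms: thiophenol, Sc1ccccc1 (two equivalents incorporated)
Why: Lewis-acid dithioacetalisation converts the aldehyde into an acyl-anion equivalent (umpolung); no stereocentre is formed.

**Step 3**
Reactants: 6, dithioacetal; 3, butenolide; 7, 3,4,5-trimethoxybenzaldehyde
Product: 8, (3S,4R,5R)-4-[(3,4-dimethoxyphenyl)bis(phenylsulfanyl)methyl]-3-[hydroxy(3,4,5-trimethoxyphenyl)methyl]-5-(l-menthyloxy)dihydrofuran-2(3H)-one, a mixture of carbinol epimers carried on together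
Conditions: 6, n-BuLi, THF, −78 °C; then 3, −78 °C; then 7, −78 °C; aq NH4Cl
Reagents that add atoms: 3,4,5-trimethoxybenzaldehyde, COc1cc(C=O)cc(OC)c1OC (with 3 and 6, all listed as reactants; n-BuLi adds nothing)
Why: In this tandem Michael addition/aldol the soft sulfur-stabilised anion adds 1,4 anti to the C5 menthyloxy group (sets C4 = R, target C4), and the enolate is then trapped anti to the bulky new C4 group (sets C3, target C3).

**Step 4**
Reactants: 8
Product: 9, (2R,3R)-2-[(3,4-dimethoxyphenyl)bis(phenylsulfanyl)methyl]-3-[hydroxy(3,4,5-trimethoxyphenyl)methyl]butane-1,4-diol (carbinol epimers); menthol is recovered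
Conditions: LiAlH4 (4 equiv), THF, 0 °C → rt; Rochelle salt work-up
Reagents that add atoms: none
Why: Hydride reduction opens the lactone, the released hemiacetal expels menthoxide, and the resulting aldehyde is reduced too; the thioketal and both C–H stereocentres are untouched.

**Step 5**
Reactants: 9
Product: 10, {(2S,3R,4R)-4-[(3,4-dimethoxyphenyl)bis(phenylsulfanyl)methyl]-2-(3,4,5-trimethoxyphenyl)oxolan-3-yl}methanol
Conditions: CSA (10 mol %), CH2Cl2 (0.02 M), 0 °C → rt; quench with Et3N
Reagents that add atoms: none
Why: In this SN1 cyclodehydration both carbinol epimers ionise to one p-methoxy-stabilised benzylic cation, only the C9-OH can close a five-membered ring (the other would give an oxetane), and the aryl ends up trans to the two cis substituents at C3 and C4, which sets C2 = S.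

**Step 6**
Reactants: 10
Product: 11, magnone B, (2S,3R,4R)
Conditions: HgO (red), BF3·OEt2, THF–H2O (9:1), 0 °C → rt; filter through Celite, brief NaHCO3 wash
Reagents that add atoms: water, O
Why: Hg(II)-assisted thioketal hydrolysis proceeds through a thionium ion that the cis CH2OH captures, so any transient enolisation passes through a cis-fused bicyclic hemiketal and the 3,4-cis relationship at C4 is retained.

**Stereochemical summary**
- C4 (R) and C3 (R) are set in step 3 by the menthyloxy acetal centre. They are never bond-broken afterwards.
- C2 (S) is set in step 5.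
- The relay acetal centre is erased in step 4.

## Compound list
1 | 5-hydroxyfuran-2(5H)-one | O=C1C=CC(O)O1 | starting material
2 | (−)-menthol | CC(C)[C@@H]1CC[C@@H](C)C[C@H]1O | starting material
3 | (5R)-5-(l-menthyloxy)furan-2(5H)-one | O=C1C=C[C@H](O[C@@H]2C[C@H](C)CC[C@H]2C(C)C)O1 | intermediate
4 | 3,4-dimethoxybenzaldehyde | COc1ccc(C=O)cc1OC | starting material
5 | thiophenol | Sc1ccccc1 | starting material
6 | veratraldehyde bis(phenylthio)acetal | COc1ccc(C(Sc2ccccc2)Sc2ccccc2)cc1OC | intermediate
7 | 3,4,5-trimethoxybenzaldehyde | COc1cc(C=O)cc(OC)c1OC | starting material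
8 | (3S,4R,5R) tandem adduct lactone (carbinol epimers) | O=C1O[C@@H](O[C@@H]2C[C@H](C)CC[C@H]2C(C)C)[C@H](C(Sc2ccccc2)(Sc2ccccc2)c2ccc(OC)c(OC)c2)[C@H]1C(O)c1cc(OC)c(OC)c(OC)c1 | intermediate
9 | (2R,3R)-triol (carbinol epimers) | OC[C@H](C(Sc1ccccc1)(Sc1ccccc1)c1ccc(OC)c(OC)c1)[C@H](CO)C(O)c1cc(OC)c(OC)c(OC)c1 | intermediate
10 | (2S,3R,4R)-THF thioketal alcohol | COc1ccc(C(Sc2ccccc2)(Sc2ccccc2)[C@H]2CO[C@H](c3cc(OC)c(OC)c(OC)c3)[C@H]2CO)cc1OC | intermediate
11 | magnone B | COc1ccc(C(=O)[C@H]2CO[C@H](c3cc(OC)c(OC)c(OC)c3)[C@H]2CO)cc1OC | target

## Step count and risks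
**Total steps:** 6. **Longest linear sequence:** 5 (1 → 3 → 8 → 9 → 10 → 11; the branch 4 → 6 → 8 onward is equal in length).

**The three steps most likely to fail**

1. **Step 5, cyclisation.**
   - Risk: the benzylic cation may instead be attacked by the electron-rich veratryl ring (aryltetralin formation) or by a neighbouring SPh group.
   - Fallback: reverse the order of events. Hydrolyse the thioketal on triol 9 first. The keto-triol should exist mainly as its five-membered hemiketal with the C9'-OH, the aroyl ring is now deactivated and sulfur is gone. Then close O1–C2 with acid, watching for epimerisation or dehydration at the ketone's α-carbon (C8).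

2. **Step 3, three-component coupling.**
   - Risk: incomplete enolate trapping or retro-aldol.
   - Fallback: replace the aldol with a C-acylation. Isolate the simple conjugate adduct, re-enolise it with LDA and acylate with 3,4,5-trimethoxybenzoyl chloride. The thermodynamically trans β-keto lactone is then reduced (NaBH4, then LiAlH4) to the same triol 9, whose carbinol configuration does not matter.

3. **Step 6, unmasking next to a β-alkoxy, epimerisable centre.**
   - Risk: epimerisation, ring-opening by β-elimination, or sulfur and mercury residues.
   - Fallback: drop the late thioketal and use a biomimetic C–H oxidation.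
     - Hydrolyse the thioketal at lactone stage 8.
     - Reduce with LiAlH4 to the tetraol.
     - Cyclise with acid to the furofuran (+)-magnolin.
     - Treat with DDQ in wet CH2Cl2. This is expected to oxidise the benzylic C–H next to the 3,4-dimethoxyphenyl ring preferentially, and the resulting hemiketal opens to magnone B.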